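**Retrosynthetic overview**
1. Target 33, (3S,5R,8S,3′R,6′R)-5,8-epoxy-5,8-dihydro-β,ε-carotene-3,3′-diol, comes from its bis-silyl ether 32, which is made in one operation from the C21 pentaenyl iodide 28 (ε half, C15 terminus) and the C19 5-hydroxy-6,7-retro-tetraenal 17 (C14 aldehyde).
2. Enabling feature: in the 2,5-dihydrofuran ring (O–C5–C6=C7–C8) the oxygen-bearing C8 is linked to C14 through C9=C10, C11=C12 and C13=C14, so C8 is the vinylogous partner of C14. A leaving group on C14 of the retro-tetraene (C6=C7, C8=C9, C10=C11, C12=C13) therefore gives the same C5-hydroxy polyenyl cation as the natural 5,6-epoxide to 5,8-furanoid rearrangement, and O(C5)→C8 closure makes the ring and the conjugated octaene together.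
3. Fragment 17 comes from lactol 10 (a loliolide-type bicycle that fixes 6Z), this from anti-epoxy aldehyde 8 (Sharpless epoxidation), this from (4R,6R)-actinol 1; the chain is built by Wittig and Horner–Wadsworth–Emmons steps.
4. Fragment 28 comes from C20 aldehyde 27 (Takai iodoolefination), this from (R)-α-ionone 18 by allylic oxidation, trans-selective reduction (C3′) and two Horner–Wadsworth–Emmons extensions.
5. Ring order: both six-membered rings are bought (1 and 18); the dihydrofuran ring is closed in the key step; desilylation ends the route.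

Key step: step 22

Remark (assumption): (4R,6R)-actinol, (R)-α-ionone and ethyl (E)-4-bromo-2-methylbut-2-enoate are taken as purchasable, the first two enantiopure; carotenoid locants are used throughout (ring C1–C6, chain C7–C15, primed for the ε half); TBS = tert-butyldimethylsilyl.

**Right-hand fragment (steps 1–13)**

Step 1
Reactants: 1 (4R,6R)-actinol
Product: 2 TBS ether of actinol
Conditions: TBSCl, imidazole, DMF, 23 °C
Reagents that add atoms: tert-butyldimethylsilyl chloride, C[Si](C)(Cl)C(C)(C)C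
Why: Silyl ether protection of the only hydroxyl; no stereocentre is touched.

Step 2
Reactants: 2 TBS ether of actinol
Product: 4 enol triflate, via lithium enolate 3 (not isolated)
Conditions: LiN(i-Pr)2, THF, −78 → 0 °C; PhNTf2, −78 → 23 °C
Reagents that add atoms: N-phenylbis(trifluoromethanesulfonimide), O=S(=O)(N(c1ccccc1)S(=O)(=O)C(F)(F)F)C(F)(F)F
Why: Enolate O-triflation (enol triflate formation); C1 is quaternary, so only C5–H can be removed and the C5=C6 triflate forms regiospecifically, the C5 centre of 2 being erased on purpose.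

Step 3
Reactants: 4 enol triflate
Product: 5 methyl cyclohexenecarboxylate
Conditions: Pd(OAc)2 (5 mol%), PPh3, CO (1 atm), Et3N, MeOH–DMF, 60 °C
Reagents that add atoms: carbon monoxide, [C-]#[O+]; methanol, CO
Why: Palladium-catalysed methoxycarbonylation of a vinyl triflate installs C7 at the ester level.

Step 4
Reactants: 5 methyl cyclohexenecarboxylate
Product: 6 allylic alcohol
Conditions: i-Bu2AlH, CH2Cl2, −78 → 0 °C; aq. potassium sodium tartrate
Reagents that add atoms: none
Why: Hydride reduction of the conjugated ester gives the allylic alcohol needed for reagent-controlled epoxidation.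

Step 5
Reactants: 6 allylic alcohol
Product: 7 anti-epoxy alcohol
Conditions: Ti(Oi-Pr)4, D-(−)-diethyl tartrate, t-BuOOH, 4 Å MS, CH2Cl2, −20 °C
Reagents that add atoms: tert-butyl hydroperoxide, CC(C)(C)OO
Why: Sharpless asymmetric epoxidation; with the D-(−)-tartrate the oxygen should be delivered to the face of C5=C6 anti to the C3 silyloxy group, which sets C5 (R) and C6 under reagent control.

Step 6
Reactants: 7 anti-epoxy alcohol
Product: 8 epoxy aldehyde
Conditions: (n-Pr4N)RuO4 (5 mol%), N-methylmorpholine N-oxide, 4 Å MS, CH2Cl2, 23 °C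
Reagents that add atoms: none
Why: Ley–Griffith oxidation of the primary alcohol; the epoxy aldehyde has no α-hydrogen and cannot epimerise.

Step 7
Reactants: 8 epoxy aldehyde
Product: 9 methyl enol ether
Conditions: Ph3P(CH2OMe)Cl, KOt-Bu, THF, 0 °C
Reagents that add atoms: (methoxymethyl)triphenylphosphonium chloride, COC[P+](c1ccccc1)(c1ccccc1)c1ccccc1.[Cl-]
Why: Wittig methoxymethylenation adds C8; the E/Z ratio of the enol ether is irrelevant.

Step 8
Reactants: 9 methyl enol ether
Product: 10 lactol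
Conditions: pyridinium p-toluenesulfonate (cat.), THF–H2O, 23 °C
Reagents that add atoms: water, O
Why: Acid-mediated enol ether hydrolysis with vinylogous opening of the oxirane at C6 (the C5–O bond stays intact, so C5 keeps its configuration); only the (6Z)-4-hydroxy enal can close to the cyclic hemiacetal, which should drain the acid-equilibrating 6E isomer.

Step 9
Reactants: 10 lactol
Product: 12 hydroxy dienal, via open hydroxy enal 11 (not isolated)
Conditions: Ph3P=C(CH3)CHO, toluene, 90 °C
Reagents that add atoms: 2-(triphenylphosphoranylidene)propanal, CC(C=O)=P(c1ccccc1)(c1ccccc1)c1ccccc1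
Why: Wittig olefination of a lactol through its open-chain tautomer with a stabilised α-methyl ylide; 6Z is inherited from the ring and the new C8=C9 bond should form E.

Step 10
Reactants: 13 ethyl (E)-4-bromo-2-methylbut-2-enoate
Product: 14 C5 phosphonate ester
Conditions: P(OEt)3, neat, 120 °C
Reagents that add atoms: triethyl phosphite, CCOP(OCC)OCC
Why: Michaelis–Arbuzov reaction of the allylic bromide.

Step 11
Reactants: 12 hydroxy dienal; 14 C5 phosphonate ester
Product: 15 hydroxy tetraenoate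
Conditions: LiN(SiMe3)2, THF, −78 → 0 °C (2.2 equiv of the anion of 14)
Reagents that add atoms: none
Why: Horner–Wadsworth–Emmons olefination at the carbon α to phosphorus, E-selective at C10=C11; the second equivalent of anion covers the free tertiary hydroxyl.

Step 12
Reactants: 15 hydroxy tetraenoate
Product: 16 tetraenediol
Conditions: i-Bu2AlH, CH2Cl2, −78 °C; aq. potassium sodium tartrate; used crude
Reagents that add atoms: none
Why: 1,2-Reduction of the conjugated ester by the aluminium hydride.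

Step 13
Reactants: 16 tetraenediol
Product: 17 hydroxy tetraenal (C19 fragment)
Conditions: MnO2, CH2Cl2, 23 °C, dark
Reagents that add atoms: none
Why: MnO2 oxidises only the primary allylic alcohol; the tertiary C5–OH is inert.

**Left-hand fragment (steps 14–21)**

Step 14
Reactants: 18 (R)-α-ionone
Product: 19 C15 nitrile
Conditions: (EtO)2P(O)CH2CN, NaH, THF, 0 → 23 °C
Reagents that add atoms: diethyl (cyanomethyl)phosphonate, CCOP(=O)(CC#N)OCC
Why: Horner–Wadsworth–Emmons olefination of the methyl ketone (9′E isomer separated); the weakly basic phosphonate anion should leave the C6′–H centre untouched.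

Step 15
Reactants: 19 C15 nitrile
Product: 20 3′-oxo nitrile
Conditions: Rh2(cap)4 (dirhodium tetrakis(caprolactamate), 1 mol%), t-BuOOH (70% aq.), ClCH2CH2Cl, 40 °C
Reagents that add atoms: tert-butyl hydroperoxide, CC(C)(C)OO
Why: Catalytic allylic C–H oxidation to the enone; C3′ is the only unhindered secondary allylic CH2 (C6′–H is shielded by the gem-dimethyl group), and base-free conditions protect the C6′ centre.

Step 16
Reactants: 20 3′-oxo nitrile
Product: 21 trans-hydroxy nitrile
Conditions: LiBH(s-Bu)3, THF, −78 °C; H2O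
Reagents that add atoms: none
Why: 1,2-Reduction of the β,β-disubstituted enone by a bulky borohydride; with the C6′ side chain pseudoaxial the hydride should come anti to the axial C1′ methyl, giving the 3′,6′-trans alcohol (3′R), the cis epimer being removed by chromatography.

Step 17
Reactants: 21 trans-hydroxy nitrile
Product: 22 silyloxy nitrile
Conditions: TBSCl, imidazole, DMF, 23 °C
Reagents that add atoms: tert-butyldimethylsilyl chloride, C[Si](C)(Cl)C(C)(C)C
Why: Silyl ether protection of the allylic alcohol; no stereocentre is touched.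

Step 18
Reactants: 22 silyloxy nitrile
Product: 24 C15 aldehyde, via N-aluminio imine 23 (not isolated)
Conditions: i-Bu2AlH, CH2Cl2, −78 °C; wet SiO2 / aq. potassium sodium tartrate
Reagents that add atoms: water, O
Why: Partial reduction of the nitrile to the aluminium imine and hydrolysis to the aldehyde; the 9′E geometry is kept.

Step 19
Reactants: 24 C15 aldehyde
Product: 25 C20 nitrile
Conditions: (EtO)2P(O)CH2C(CH3)=CHCN, NaH, THF, 0 °C
Reagents that add atoms: diethyl (3-cyano-2-methylallyl)phosphonate, CCOP(=O)(CC(C)=CC#N)OCC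
Why: Horner–Wadsworth–Emmons chain extension by the C5 unit, E at the new C11′=C12′ bond (13′E isomer separated).

Step 20
Reactants: 25 C20 nitrile
Product: 27 C20 aldehyde, via N-aluminio imine 26 (not isolated)
Conditions: i-Bu2AlH, CH2Cl2, −78 °C; wet SiO2 / aq. potassium sodium tartrate
Reagents that add atoms: water, O
Why: Partial nitrile reduction and hydrolysis to the polyenal, as in step 18.

Step 21
Reactants: 27 C20 aldehyde
Product: 28 C21 pentaenyl iodide
Conditions: CrCl2, CHI3, THF–dioxane, 0 °C, dark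
Reagents that add atoms: iodoform, IC(I)I
Why: Takai iodoolefination (gem-dichromium reagent formed from CHI3 and CrCl2) adds C15 as an E-vinyl iodide.

**Union and end game (steps 22–23)**

Step 22
Reactants: 17 hydroxy tetraenal (C19 fragment); 28 C21 pentaenyl iodide
Product: 32 bis-TBS ether of the target, via alkenylchromium dichloride 29 (not isolated), via C14 carbinol 30 (not isolated), via polyenyl cation 31 (not isolated)
Conditions: CrCl2, NiCl2 (cat.), DMSO–THF, 23 °C, dark; aq. work-up; then HCl (0.01 M in Et2O), −20 °C; NaHCO3; chromatography (C8 epimers separated, 8R epimer returned to the acid)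
Reagents that add atoms: none
Why: Proposed new method: a Nozaki–Hiyama–Kishi coupling (nickel-catalysed insertion into the C15–I bond of 28, transfer to trivalent chromium, 1,2-addition of 29 to the C14 aldehyde of 17 with the free C5–OH tolerated) forms C14–C15 and gives carbinol 30, whose C14–OH lies between a tetraenyl and a pentaenyl arm, so that trace acid should ionise it to cation 31 (charge spread over C6, C8, C10, C12, C14 and on to C7′). This is the same cation through which 5,6-epoxy carotenoids rearrange to 5,8-furanoid oxides; the closest known reaction types are that epoxide–furanoid rearrangement and the acid-induced allylic transposition of polyene carbinols. The tertiary oxygen on C5 closes on C8 in a 5-exo-trig mode with respect to the C8=C9 unit (ring O–C5–C6=C7–C8), which moves the chain double bonds to C9=C10, C11=C12 and C13=C14 and so creates the dihydrofuran and the all-E octaene in one event. The step is stereoconvergent for both C14 epimers of 30 and for any 6E, s-cis or Z material, all of which pass through planar 31, while C5 (R) is untouched. The new centre C8 is set by the face of C8 that the oxygen reaches (chain syn to the C5 methyl gives the required 8S); C5 biases this only weakly, so both C8 epimers must be expected, but the doubly allylic C8–O bond re-ionises to 31 under the same acid, so the separated 8R epimer is returned to the acid and funnelled to 8S over a few cycles. The selectivities needed are ionisation at C14 rather than at the allylic C3′–OSi (secured by the far greater stabilisation of the polyenyl cation) and capture by oxygen rather than proton loss (secured by the 6Z-held hydroxyl next to C8, C6 and C8 having no adjacent C–H).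

Step 23
Reactants: 32 bis-TBS ether of the target
Product: 33 target diol
Conditions: Bu4NF, THF, 0 → 23 °C, dark
Reagents that add atoms: none
Why: Fluoride-mediated cleavage of both silyl ethers under basic conditions, which should not ionise the acid-labile C8–O bond, so C8 is not scrambled.

**Compound list**
1 | (4R,6R)-4-hydroxy-2,2,6-trimethylcyclohexanone (actinol) | O=C1C(C)(C)C[C@H](O)C[C@H]1C | starting material
2 | (4R,6R)-4-(tert-butyldimethylsilyloxy)-2,2,6-trimethylcyclohexanone | O=C1C(C)(C)C[C@H](O[Si](C)(C)C(C)(C)C)C[C@H]1C | intermediate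
3 | lithium (4R)-4-(TBS-oxy)-2,6,6-trimethylcyclohex-1-en-1-olate | CC1=C(O[Li])C(C)(C)C[C@H](O[Si](C)(C)C(C)(C)C)C1 | intermediate
4 | (4R)-4-(TBS-oxy)-2,6,6-trimethylcyclohex-1-en-1-yl trifluoromethanesulfonate | CC1=C(OS(=O)(=O)C(F)(F)F)C(C)(C)C[C@H](O[Si](C)(C)C(C)(C)C)C1 | intermediate
5 | methyl (4R)-4-(TBS-oxy)-2,6,6-trimethylcyclohex-1-ene-1-carboxylate | CC1=C(C(=O)OC)C(C)(C)C[C@H](O[Si](C)(C)C(C)(C)C)C1 | intermediate
6 | [(4R)-4-(TBS-oxy)-2,6,6-trimethylcyclohex-1-en-1-yl]methanol | CC1=C(CO)C(C)(C)C[C@H](O[Si](C)(C)C(C)(C)C)C1 | intermediate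
7 | (3S,5R,6R)-5,6-epoxy alcohol, [4-(TBS-oxy)-2,2,6-trimethyl-7-oxabicyclo[4.1.0]heptan-1-yl]methanol, oxirane oxygen trans to the silyloxy group | OC[C@]12C(C)(C)C[C@H](O[Si](C)(C)C(C)(C)C)C[C@@]1(C)O2 | intermediate
8 | (3S,5R,6S)-5,6-epoxy aldehyde, 4-(TBS-oxy)-2,2,6-trimethyl-7-oxabicyclo[4.1.0]heptane-1-carbaldehyde, oxirane trans to OSi | O=C[C@]12C(C)(C)C[C@H](O[Si](C)(C)C(C)(C)C)C[C@@]1(C)O2 | intermediate
9 | (3S,5R,6S)-1-(2-methoxyvinyl) epoxide (E/Z mixture at the enol ether) | COC=C[C@]12C(C)(C)C[C@H](O[Si](C)(C)C(C)(C)C)C[C@@]1(C)O2 | intermediate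
10 | (6S,7aR)-6-(TBS-oxy)-4,4,7a-trimethyl-2,4,5,6,7,7a-hexahydrobenzofuran-2-ol (both C2 epimers) | OC1C=C2C(C)(C)C[C@H](O[Si](C)(C)C(C)(C)C)C[C@@]2(C)O1 | intermediate
11 | (2Z)-2-[(2R,4S)-4-(TBS-oxy)-2-hydroxy-2,6,6-trimethylcyclohexylidene]acetaldehyde | O=C/C=C1/C(C)(C)C[C@H](O[Si](C)(C)C(C)(C)C)C[C@@]1(C)O | intermediate
12 | (2E,4Z)-4-[(2R,4S)-4-(TBS-oxy)-2-hydroxy-2,6,6-trimethylcyclohexylidene]-2-methylbut-2-enal | O=C/C(C)=C/C=C1/C(C)(C)C[C@H](O[Si](C)(C)C(C)(C)C)C[C@@]1(C)O | intermediate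
13 | ethyl (E)-4-bromo-2-methylbut-2-enoate | CCOC(=O)/C(C)=C/CBr | starting material
14 | ethyl (E)-4-(diethoxyphosphoryl)-2-methylbut-2-enoate | CCOC(=O)/C(C)=C/CP(=O)(OCC)OCC | intermediate
15 | ethyl (2E,4E,6E,8Z)-8-[(2R,4S)-4-(TBS-oxy)-2-hydroxy-2,6,6-trimethylcyclohexylidene]-2,6-dimethylocta-2,4,6-trienoate | CCOC(=O)/C(C)=C/C=C/C(C)=C/C=C1/C(C)(C)C[C@H](O[Si](C)(C)C(C)(C)C)C[C@@]1(C)O | intermediate
16 | (2E,4E,6E,8Z)-8-[(2R,4S)-4-(TBS-oxy)-2-hydroxy-2,6,6-trimethylcyclohexylidene]-2,6-dimethylocta-2,4,6-trien-1-ol | OC/C(C)=C/C=C/C(C)=C/C=C1/C(C)(C)C[C@H](O[Si](C)(C)C(C)(C)C)C[C@@]1(C)O | intermediate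
17 | (2E,4E,6E,8Z)-8-[(2R,4S)-4-(TBS-oxy)-2-hydroxy-2,6,6-trimethylcyclohexylidene]-2,6-dimethylocta-2,4,6-trienal (C19 5-hydroxy-6,7-retro-tetraenal; aldehyde carbon = C14) | O=C/C(C)=C/C=C/C(C)=C/C=C1/C(C)(C)C[C@H](O[Si](C)(C)C(C)(C)C)C[C@@]1(C)O | intermediate
18 | (R)-α-ionone | CC1=CCCC(C)(C)[C@H]1/C=C/C(C)=O | starting material
19 | (2E,4E)-3-methyl-5-[(1R)-2,6,6-trimethylcyclohex-2-en-1-yl]penta-2,4-dienenitrile | CC1=CCCC(C)(C)[C@H]1/C=C/C(C)=C/C#N | intermediate
20 | (2E,4E)-3-methyl-5-[(1R)-2,6,6-trimethyl-4-oxocyclohex-2-en-1-yl]penta-2,4-dienenitrile | CC1=CC(=O)CC(C)(C)[C@H]1/C=C/C(C)=C/C#N | intermediate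
21 | (2E,4E)-5-[(1R,4R)-4-hydroxy-2,6,6-trimethylcyclohex-2-en-1-yl]-3-methylpenta-2,4-dienenitrile | CC1=C[C@H](O)CC(C)(C)[C@H]1/C=C/C(C)=C/C#N | intermediate
22 | (2E,4E)-5-[(1R,4R)-4-(TBS-oxy)-2,6,6-trimethylcyclohex-2-en-1-yl]-3-methylpenta-2,4-dienenitrile | CC1=C[C@H](O[Si](C)(C)C(C)(C)C)CC(C)(C)[C@H]1/C=C/C(C)=C/C#N | intermediate
23 | N-(diisobutylaluminio) imine of 24 | CC1=C[C@H](O[Si](C)(C)C(C)(C)C)CC(C)(C)[C@H]1/C=C/C(C)=C/C=N[Al](CC(C)C)CC(C)C | intermediate
24 | (2E,4E)-5-[(1R,4R)-4-(TBS-oxy)-2,6,6-trimethylcyclohex-2-en-1-yl]-3-methylpenta-2,4-dienal | CC1=C[C@H](O[Si](C)(C)C(C)(C)C)CC(C)(C)[C@H]1/C=C/C(C)=C/C=O | intermediate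
25 | (2E,4E,6E,8E)-9-[(1R,4R)-4-(TBS-oxy)-2,6,6-trimethylcyclohex-2-en-1-yl]-3,7-dimethylnona-2,4,6,8-tetraenenitrile | CC1=C[C@H](O[Si](C)(C)C(C)(C)C)CC(C)(C)[C@H]1/C=C/C(C)=C/C=C/C(C)=C/C#N | intermediate
26 | N-(diisobutylaluminio) imine of 27 | CC1=C[C@H](O[Si](C)(C)C(C)(C)C)CC(C)(C)[C@H]1/C=C/C(C)=C/C=C/C(C)=C/C=N[Al](CC(C)C)CC(C)C | intermediate
27 | (2E,4E,6E,8E)-9-[(1R,4R)-4-(TBS-oxy)-2,6,6-trimethylcyclohex-2-en-1-yl]-3,7-dimethylnona-2,4,6,8-tetraenal | CC1=C[C@H](O[Si](C)(C)C(C)(C)C)CC(C)(C)[C@H]1/C=C/C(C)=C/C=C/C(C)=C/C=O | intermediate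
28 | (1E,3E,5E,7E,9E)-1-iodo-4,8-dimethyl-10-[(1R,4R)-4-(TBS-oxy)-2,6,6-trimethylcyclohex-2-en-1-yl]deca-1,3,5,7,9-pentaene (iodine on C15) | CC1=C[C@H](O[Si](C)(C)C(C)(C)C)CC(C)(C)[C@H]1/C=C/C(C)=C/C=C/C(C)=C/C=C/I | intermediate
29 | pentaenylchromium dichloride from 28 (trivalent chromium on C15) | CC1=C[C@H](O[Si](C)(C)C(C)(C)C)CC(C)(C)[C@H]1/C=C/C(C)=C/C=C/C(C)=C/C=C/[Cr](Cl)Cl | intermediate
30 | C40 carbinol, C14–OH (both C14 epimers), 6Z, otherwise all-E, C5–OH free | CC1=C[C@H](O[Si](C)(C)C(C)(C)C)CC(C)(C)[C@H]1/C=C/C(C)=C/C=C/C(C)=C/C=C/C(O)/C(C)=C/C=C/C(C)=C/C=C1/C(C)(C)C[C@H](O[Si](C)(C)C(C)(C)C)C[C@@]1(C)O | intermediate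
31 | C5-hydroxy polyenyl cation (one resonance form, charge drawn on C8) | CC1=C[C@H](O[Si](C)(C)C(C)(C)C)CC(C)(C)[C@H]1/C=C/C(C)=C/C=C/C(C)=C/C=C/C=C(C)/C=C/C=C(\C)[CH+]/C=C1/C(C)(C)C[C@H](O[Si](C)(C)C(C)(C)C)C[C@@]1(C)O | intermediate
32 | (3S,5R,8S,3′R,6′R)-3,3′-bis(TBS-oxy)-5,8-epoxy-5,8-dihydro-β,ε-carotene | CC1=C[C@H](O[Si](C)(C)C(C)(C)C)CC(C)(C)[C@H]1/C=C/C(C)=C/C=C/C(C)=C/C=C/C=C(C)/C=C/C=C(\C)[C@@H]1C=C2C(C)(C)C[C@H](O[Si](C)(C)C(C)(C)C)C[C@@]2(C)O1 | intermediate
33 | (3S,5R,8S,3′R,6′R)-5,8-epoxy-5,8-dihydro-β,ε-carotene-3,3′-diol (CNP0219251.2) | CC1=C[C@H](O)CC(C)(C)[C@H]1/C=C/C(C)=C/C=C/C(C)=C/C=C/C=C(C)/C=C/C=C(\C)[C@@H]1C=C2C(C)(C)C[C@H](O)C[C@@]2(C)O1 | target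

**Step count and risks**

Total step count: 23. Longest linear sequence: 14 steps (1–9, 11–13, 22, 23, from actinol).

Steps most likely to fail:

1. Step 22 (Proposed new method). What may go wrong: ring closure on both faces of C8 with little preference (poor facial selectivity), loss of cation 31 by proton loss from C6′–H or the chain methyl groups before the oxygen closes, and degradation of the pentaenyl iodide during the chromium-mediated addition. Fallback with known chemistry, in which the dihydrofuran is closed first and stereospecifically and C14–C15 is then made by cross-coupling: it sets out from epoxy aldehyde 8. Seyferth–Gilbert homologation with dimethyl (1-diazo-2-oxopropyl)phosphonate (K2CO3, MeOH) would give the epoxy alkyne F1. Sonogashira coupling with (E)-3-iodobut-2-en-1-ol [Pd(PPh3)4, CuI, i-Pr2NH] would give the epoxy enynol F2. i-Bu2AlH would open the alkynyl oxirane by SN2′ hydride delivery to the (6R)-allenic diol F3, the allenol of the natural allenic carotenoid end group. AgNO3 (cat., acetone, dark) would cycloisomerise the α-hydroxyallene (5-endo) to the dihydrofuran alcohol F4 with axis-to-centre chirality transfer; the (6R) axis places C9 on the side of the C5 methyl, which is 8S. MnO2 would give the furanoid aldehyde F5. Horner–Wadsworth–Emmons reaction with diethyl [(E)-2-methyl-3-(tributylstannyl)prop-2-enyl]phosphonate (NaH, THF) would give the trienylstannane F6. Stille coupling of F6 with iodide 28 [Pd2(dba)3, AsPh3, NMP, 40 °C] forms C14–C15 and comes back to the route at 32.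

2. Step 9. What may go wrong: the hindered lactol may open too slowly at the temperature the stabilised ylide needs, and prolonged heating may isomerise the 6Z enal or let the C5 hydroxyl add back to C8 (intramolecular oxa-Michael addition). Fallback with anion-driven opening at low temperature and later adjustment of the oxidation level: it sets out from lactol 10. Horner–Wadsworth–Emmons reaction with triethyl 2-phosphonopropionate (NaH, THF, 0 °C; the alkoxide opens the lactol and the α-methyl enoate is a poor Michael acceptor) would give the hydroxy dienoate F7. i-Bu2AlH would give the diol F8. MnO2 oxidises only the primary allylic alcohol of F8 and comes back to the route at 12.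

3. Step 21. What may go wrong: erosion of E selectivity and decomposition of the light- and radical-sensitive pentaenyl iodide under the CrCl2/CHI3 conditions. Fallback through an alkyne instead of a one-carbon chromium carbenoid: it sets out from aldehyde 27. Seyferth–Gilbert homologation with dimethyl (1-diazo-2-oxopropyl)phosphonate (K2CO3, MeOH, 0 °C) would give the terminal polyenyne F9. Syn-hydrozirconation with Cp2Zr(H)Cl (THF, 23 °C) would give the E-alkenylzirconocene chloride F10. Iodinolysis of F10 (I2, 0 °C) replaces zirconium with retention and comes back to the route at 28.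

Further compounds
F1 | step 22 | (3S,5R,6R)-1-ethynyl-4-(TBS-oxy)-2,2,6-trimethyl-7-oxabicyclo[4.1.0]heptane (epoxy alkyne, oxirane trans to OSi; same spatial arrangement as in 8) | C#C[C@]12C(C)(C)C[C@H](O[Si](C)(C)C(C)(C)C)C[C@@]1(C)O2
F2 | step 22 | (E)-epoxy enynol, 3-methyl-5-(epoxycyclohexyl)pent-2-en-4-yn-1-ol | OC/C=C(C)/C#C[C@]12C(C)(C)C[C@H](O[Si](C)(C)C(C)(C)C)C[C@@]1(C)O2
F3 | step 22 | (3S,5R,6R)-allenic diol, 9E (the 6R allene axis is stated here; the line notation does not carry it) | OC/C=C(C)/C=C=C1C(C)(C)C[C@H](O[Si](C)(C)C(C)(C)C)C[C@@]1(C)O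
F4 | step 22 | (3S,5R,8S)-furanoid allylic alcohol, (E)-3-[(2S,6S,7aR)-6-(TBS-oxy)-4,4,7a-trimethyl-2,4,5,6,7,7a-hexahydrobenzofuran-2-yl]but-2-en-1-ol | OC/C=C(\C)[C@@H]1C=C2C(C)(C)C[C@H](O[Si](C)(C)C(C)(C)C)C[C@@]2(C)O1
F5 | step 22 | (3S,5R,8S)-furanoid enal (aldehyde carbon = C11) | O=C/C=C(\C)[C@@H]1C=C2C(C)(C)C[C@H](O[Si](C)(C)C(C)(C)C)C[C@@]2(C)O1
F6 | step 22 | (3S,5R,8S)-furanoid C19 trienylstannane (tributyltin on C14, all-E) | CCCC[Sn](CCCC)(CCCC)/C=C(C)/C=C/C=C(\C)[C@@H]1C=C2C(C)(C)C[C@H](O[Si](C)(C)C(C)(C)C)C[C@@]2(C)O1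
F7 | step 9 | ethyl (2E,4Z)-4-[(2R,4S)-4-(TBS-oxy)-2-hydroxy-2,6,6-trimethylcyclohexylidene]-2-methylbut-2-enoate | CCOC(=O)/C(C)=C/C=C1/C(C)(C)C[C@H](O[Si](C)(C)C(C)(C)C)C[C@@]1(C)O
F8 | step 9 | (2E,4Z)-4-[(2R,4S)-4-(TBS-oxy)-2-hydroxy-2,6,6-trimethylcyclohexylidene]-2-methylbut-2-en-1-ol | OC/C(C)=C/C=C1/C(C)(C)C[C@H](O[Si](C)(C)C(C)(C)C)C[C@@]1(C)O
F9 | step 21 | C21 terminal polyenyne from 27 (all-E) | CC1=C[C@H](O[Si](C)(C)C(C)(C)C)CC(C)(C)[C@H]1/C=C/C(C)=C/C=C/C(C)=C/C#C
F10 | step 21 | chlorobis(cyclopentadienyl)(pentaenyl)zirconium from F9 (E, Zr on C15) | CC1=C[C@H](O[Si](C)(C)C(C)(C)C)CC(C)(C)[C@H]1/C=C/C(C)=C/C=C/C(C)=C/C=C/[Zr](Cl)(C1C=CC=C1)C1C=CC=C1
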